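**Retrosynthetic overview**

The target is (2S)-4',7-dihydroxyflavan-(4β→8)-(−)-epiafzelechin-(4β→8)-(−)-epiafzelechin. All aryl rings and the two pyran rings of the epiafzelechin units are bought in, so the only ring made is the pyran ring of the upper unit (O1, C2, C3, C4, C4a, C8a), and it is closed last.
Enabling feature: C4 of that ring is a methine carbon held between two electron-rich aromatic carbons, C4a of the resorcinol-type ring A of the upper unit (para to the C7 oxygen) and C8 of the phloroglucinol-type ring A of the middle unit. It is therefore a latent aldehyde carbon awaiting twofold arylation.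
Key disconnection (one operation): C4–C4a (ring closure) and C4–C8 (interflavan bond) are cut together, giving the acyclic (S)-3-aryloxy-3-arylpropanal 14 and the benzylated epiafzelechin-(4β→8)-epiafzelechin dimer 5. C4 is set trans to the preset C2.
Aldehyde 14: 4-hydroxybenzaldehyde, pivalate, Keck allylation (C2 stereocentre), Mitsunobu etherification with 3-(benzyloxy)phenol (inversion, C2–O1 bond), ozonolysis.
Dimer 5: benzylation of (−)-epiafzelechin, DDQ oxidation at C4, Lewis-acid 4β→8 coupling. End game: depivaloylation and hydrogenolysis.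

Key step: step 8

Assumption: (−)-epiafzelechin, the (2R,3R)-flavan-3-ol that forms the middle and lower units, is bought as a chiral-pool compound (natural-product reference grade), so its heterocycles are not made in the route.

**Route**

Step 1
Reactants: 1 (−)-epiafzelechin
Product: 2 5,7,4'-tri-O-benzyl-(−)-epiafzelechin
Conditions: BnBr (3.3 equiv), K2CO3 (3.5 equiv), DMF, 0 °C to rt, N2
Reagents that add atoms: benzyl bromide, BrCc1ccccc1
Why: Williamson ether synthesis: K2CO3 deprotonates only the three phenols (the C3 alcohol stays free) and no stereocentre is touched.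

Step 2
Reactants: 2 5,7,4'-tri-O-benzyl-(−)-epiafzelechin
Product: 4 4β-(2-ethoxyethoxy)-5,7,4'-tri-O-benzyl-(−)-epiafzelechin, via C4 cation 3 (not isolated)
Conditions: DDQ (2 equiv), 2-ethoxyethanol (5 equiv), CH2Cl2, rt
Reagents that add atoms: 2-ethoxyethanol, CCOCCO
Why: Oxidative benzylic etherification: DDQ abstracts hydride from C4 to give the quinone-methide-type cation 3, stabilised by the 5,7-dialkoxy ring A, and the alcohol adds anti to the C3 hydroxyl (3,4-trans), which sets the 4β configuration.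

Step 3
Reactants: 4 4β-(2-ethoxyethoxy)-5,7,4'-tri-O-benzyl-(−)-epiafzelechin; 2 5,7,4'-tri-O-benzyl-(−)-epiafzelechin (4 equiv, excess recovered)
Product: 5 5,7,4'-tri-O-benzyl-(−)-epiafzelechin-(4β→8)-5,7,4'-tri-O-benzyl-(−)-epiafzelechin
Conditions: TMSOTf (0.5 equiv), CH2Cl2, −78 °C; then sat. aq. NaHCO3
Reagents that add atoms: none
Why: Friedel–Crafts flavanylation (biomimetic proanthocyanidin coupling): TMSOTf ionises the 4-ether of 4 back to the C4 benzylic cation already numbered 3 in step 2, and C8 of 2 (the ring A position flanked by the ring oxygen) attacks its β face anti to the C2 aryl and C3 hydroxyl groups (3,4-trans, 4β→8), while the excess of 2 holds back oligomerisation.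

Step 4
Reactants: 6 4-hydroxybenzaldehyde
Product: 7 4-formylphenyl pivalate
Conditions: PivCl (1.2 equiv), Et3N (1.5 equiv), DMAP (cat.), CH2Cl2, 0 °C to rt
Reagents that add atoms: pivaloyl chloride, CC(C)(C)C(=O)Cl
Why: DMAP-catalysed acylation of the phenol; the pivalate turns the para oxygen into a poor donor, so the benzylic C–O bond made in step 6 should ionise neither in the Mitsunobu reaction nor under the Lewis acid of step 8.

Step 5
Reactants: 7 4-formylphenyl pivalate; 8 allyltributylstannane (1.5 equiv)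
Product: 10 4-[(1R)-1-hydroxybut-3-en-1-yl]phenyl pivalate, via stannyl ether 9 (not isolated)
Conditions: (R)-BINOL (20 mol %), Ti(OiPr)4 (10 mol %), 4 Å MS, CH2Cl2, −20 °C; then sat. aq. NaHCO3
Reagents that add atoms: none
Why: Keck asymmetric allylation: the (R)-BINOL–titanium Lewis acid binds the aldehyde and the allylstannane adds to its Re face, which sets the (R)-carbinol centre (the future C2, before inversion).

Step 6
Reactants: 10 4-[(1R)-1-hydroxybut-3-en-1-yl]phenyl pivalate; 11 3-(benzyloxy)phenol (1.2 equiv)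
Product: 12 4-[(1S)-1-[3-(benzyloxy)phenoxy]but-3-en-1-yl]phenyl pivalate
Conditions: PPh3 (1.5 equiv), DIAD (1.5 equiv), toluene, 0 °C to rt
Reagents that add atoms: none
Why: Mitsunobu etherification: the phenoxide of 11 displaces the alkoxyphosphonium ion by SN2 with inversion (R to S), giving the C2–O1 bond in the configuration of the target; the electron-poor pivaloyloxyphenyl group suppresses SN1 leakage.

Step 7
Reactants: 12 4-[(1S)-1-[3-(benzyloxy)phenoxy]but-3-en-1-yl]phenyl pivalate
Product: 14 4-[(1S)-1-[3-(benzyloxy)phenoxy]-3-oxopropyl]phenyl pivalate, via ozonide 13 (not isolated)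
Conditions: O3, CH2Cl2, −78 °C (Sudan red 7B end point); then PPh3 (1.2 equiv), −78 °C to rt; used crude
Reagents that add atoms: ozone, [O-][O+]=O
Why: Ozonolysis (Criegee mechanism) with reductive work-up: the terminal alkene reacts far faster than the aryl ether rings, one carbon is lost as formaldehyde and the C2 stereocentre is untouched; 14 is used at once because β-aryloxy aldehydes can eliminate the phenol.

Step 8
Reactants: 14 4-[(1S)-1-[3-(benzyloxy)phenoxy]-3-oxopropyl]phenyl pivalate; 5 5,7,4'-tri-O-benzyl-(−)-epiafzelechin-(4β→8)-5,7,4'-tri-O-benzyl-(−)-epiafzelechin (1.5 equiv, excess recovered)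
Product: 17 (2S)-7-O-benzyl-4'-O-pivaloyl-4',7-dihydroxyflavan-(4β→8)-[5,7,4'-tri-O-benzyl-(−)-epiafzelechin]-(4β→8)-[5,7,4'-tri-O-benzyl-(−)-epiafzelechin], via flavan-4-ol 15 (not isolated), via flavan-4-yl cation 16 (not isolated)
Conditions: TMSOTf (0.2 equiv), 4 Å MS, CH2Cl2 (0.02 M), −40 °C, slow addition of 14 to 5 and the acid; Et3N quench
Reagents that add atoms: none
Why: Proposed new method: TMSOTf activates the aldehyde of 14, whose carbonyl carbon is attacked by the carbon of the 3-(benzyloxy)phenoxy ring that lies ortho to the ether oxygen and para to OBn (Friedel–Crafts hydroxyalkylation, 6-exo-trig with respect to the carbonyl group, arene π bond endo), closing the pyran ring as flavan-4-ol 15; 15 ionises at once to the para-alkoxy-stabilised cation 16, which is captured by C8 of the upper unit of 5 to forge the C4–C8 interflavan bond. The closest known reaction types are the acid-mediated twofold arylation of aldehydes (Baeyer diarylmethane condensation), the cyclisation of 3-aryloxypropanals to chroman-4-ols and 2H-chromenes, and the Friedel–Crafts flavanylation of phloroglucinol-type rings by flavan-4-ols and 4-alkoxyflavans as in step 3; their merger in one flask on a 3-aryl-3-aryloxypropanal is what is new. The new C4 stereocentre is controlled by the existing C2 centre: cation 16 is a half-chair with the C2 aryl group pseudo-equatorial, and the nucleophile should add pseudo-axially on the face anti to that aryl group to give the 2,4-trans (4β) isomer, as in the capture of flavan-4-yl cations by phenols; C2 is not involved and the pivalate keeps the C2–O1 bond from ionising. Three selectivities are needed: ring closure rather than a second intermolecular arylation at the aldehyde carbon (secured by the intramolecular six-membered closure, high dilution and slow addition of 14), closure para and not ortho to OBn (para activation and sterics), and attack by C8 of the upper unit of 5 and not by either C6 (C8 is the only free ring A position flanked by the ring oxygen, and C8 of the lower unit is blocked). If 5 attacks the aldehyde before the ring closes, the resulting diarylcarbinol ionises and closes the same ring, so both orders converge on 17. Dehydration of 15 to the flav-3-ene is harmless because protonation at C3 returns cation 16.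

Step 9
Reactants: 17 hepta-O-benzyl 4'-O-pivaloyl trimer
Product: 18 (2S)-7-O-benzyl-4',7-dihydroxyflavan-(4β→8)-[5,7,4'-tri-O-benzyl-(−)-epiafzelechin]-(4β→8)-[5,7,4'-tri-O-benzyl-(−)-epiafzelechin]
Conditions: K2CO3 (0.5 equiv), MeOH/THF (1:1), rt
Reagents that add atoms: none
Why: Base-catalysed transesterification (methanolysis) of the aryl pivalate; benzyl ethers and interflavan bonds are inert, and the mild base at room temperature should not open ring C through a quinone methide.

Step 10
Reactants: 18 hepta-O-benzyl trimer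
Product: 19 (2S)-4',7-dihydroxyflavan-(4β→8)-(−)-epiafzelechin-(4β→8)-(−)-epiafzelechin (target; upper unit 2S,4R; middle unit 2R,3R,4S; lower unit 2R,3R)
Conditions: H2 (1 atm), Pd(OH)2/C, THF/MeOH/H2O (20:1:1), rt; filtration, lyophilisation
Reagents that add atoms: none
Why: Hydrogenolysis of the seven benzyl ethers under neutral conditions, the usual last step for benzylated proanthocyanidins; no stereocentre is affected.

**Compound list**

1 | (−)-epiafzelechin, (2R,3R)-2-(4-hydroxyphenyl)chromane-3,5,7-triol | Oc1cc(O)c2c(c1)O[C@H](c1ccc(O)cc1)[C@H](O)C2 | starting material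
2 | 5,7,4'-tri-O-benzyl-(−)-epiafzelechin | O(Cc1ccccc1)c1cc(OCc2ccccc2)c2c(c1)O[C@H](c1ccc(OCc3ccccc3)cc1)[C@H](O)C2 | intermediate
3 | C4 benzylic cation of 2 | O(Cc1ccccc1)c1cc(OCc2ccccc2)c2c(c1)O[C@H](c1ccc(OCc3ccccc3)cc1)[C@H](O)[CH+]2 | intermediate (not isolated)
4 | 4β-(2-ethoxyethoxy)-5,7,4'-tri-O-benzyl-(−)-epiafzelechin (2,3-cis-3,4-trans) | O(Cc1ccccc1)c1cc(OCc2ccccc2)c2c(c1)O[C@H](c1ccc(OCc3ccccc3)cc1)[C@H](O)[C@H]2OCCOCC | intermediate
5 | 5,7,4'-tri-O-benzyl-(−)-epiafzelechin-(4β→8)-5,7,4'-tri-O-benzyl-(−)-epiafzelechin (both C3 hydroxyls free, C8 of the upper unit free) | c1c(OCc3ccccc3)cc(OCc3ccccc3)c2c1O[C@H](c1ccc(OCc3ccccc3)cc1)[C@H](O)[C@H]2c1c(OCc3ccccc3)cc(OCc3ccccc3)c2c1O[C@H](c1ccc(OCc3ccccc3)cc1)[C@H](O)C2 | intermediate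
6 | 4-hydroxybenzaldehyde | O=Cc1ccc(O)cc1 | starting material
7 | 4-formylphenyl pivalate | CC(C)(C)C(=O)Oc1ccc(C=O)cc1 | intermediate
8 | allyltributylstannane | C=CC[Sn](CCCC)(CCCC)CCCC | starting material
9 | tributylstannyl ether of 10, (R) | CC(C)(C)C(=O)Oc1ccc(cc1)[C@H](O[Sn](CCCC)(CCCC)CCCC)CC=C | intermediate (not isolated)
10 | 4-[(1R)-1-hydroxybut-3-en-1-yl]phenyl pivalate | CC(C)(C)C(=O)Oc1ccc(cc1)[C@H](O)CC=C | intermediate
11 | 3-(benzyloxy)phenol | Oc1cccc(OCc2ccccc2)c1 | starting material
12 | 4-[(1S)-1-[3-(benzyloxy)phenoxy]but-3-en-1-yl]phenyl pivalate | CC(C)(C)C(=O)Oc1ccc(cc1)[C@@H](Oc1cccc(OCc2ccccc2)c1)CC=C | intermediate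
13 | 4-[(1S)-1-[3-(benzyloxy)phenoxy]-2-(1,2,4-trioxolan-3-yl)ethyl]phenyl pivalate (ozonide, epimers at the trioxolane carbon) | CC(C)(C)C(=O)Oc1ccc(cc1)[C@@H](Oc1cccc(OCc2ccccc2)c1)CC1OCOO1 | intermediate (not isolated)
14 | 4-[(1S)-1-[3-(benzyloxy)phenoxy]-3-oxopropyl]phenyl pivalate | CC(C)(C)C(=O)Oc1ccc(cc1)[C@@H](Oc1cccc(OCc2ccccc2)c1)CC=O | intermediate
15 | (2S)-7-(benzyloxy)-4'-(pivaloyloxy)flavan-4-ol (C4 epimers) | CC(C)(C)C(=O)Oc1ccc(cc1)[C@@H]1CC(O)c2ccc(OCc3ccccc3)cc2O1 | intermediate (not isolated)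
16 | (2S)-7-(benzyloxy)-4'-(pivaloyloxy)flavan-4-yl cation | CC(C)(C)C(=O)Oc1ccc(cc1)[C@@H]1C[CH+]c2ccc(OCc3ccccc3)cc2O1 | intermediate (not isolated)
17 | (2S)-7-O-benzyl-4'-O-pivaloyl-4',7-dihydroxyflavan-(4β→8)-[5,7,4'-tri-O-benzyl-(−)-epiafzelechin]-(4β→8)-[5,7,4'-tri-O-benzyl-(−)-epiafzelechin] (upper unit 2,4-trans) | CC(C)(C)C(=O)Oc1ccc([C@@H]2C[C@@H](c3c(OCc5ccccc5)cc(OCc5ccccc5)c4c3O[C@H](c3ccc(OCc5ccccc5)cc3)[C@H](O)[C@H]4c3c(OCc5ccccc5)cc(OCc5ccccc5)c4c3O[C@H](c3ccc(OCc5ccccc5)cc3)[C@H](O)C4)c3ccc(OCc5ccccc5)cc3O2)cc1 | intermediate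
18 | (2S)-7-O-benzyl-4',7-dihydroxyflavan-(4β→8)-[5,7,4'-tri-O-benzyl-(−)-epiafzelechin]-(4β→8)-[5,7,4'-tri-O-benzyl-(−)-epiafzelechin] (free 4'-OH on the upper unit) | Oc1ccc([C@@H]2C[C@@H](c3c(OCc5ccccc5)cc(OCc5ccccc5)c4c3O[C@H](c3ccc(OCc5ccccc5)cc3)[C@H](O)[C@H]4c3c(OCc5ccccc5)cc(OCc5ccccc5)c4c3O[C@H](c3ccc(OCc5ccccc5)cc3)[C@H](O)C4)c3ccc(OCc5ccccc5)cc3O2)cc1 | intermediate
19 | (2S)-4',7-dihydroxyflavan-(4β→8)-(−)-epiafzelechin-(4β→8)-(−)-epiafzelechin | Oc1ccc([C@@H]2C[C@@H](c3c(O)cc(O)c4c3O[C@H](c3ccc(O)cc3)[C@H](O)[C@H]4c3c(O)cc(O)c4c3O[C@H](c3ccc(O)cc3)[C@H](O)C4)c3ccc(O)cc3O2)cc1 | target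

**Step count and risks**

Total step count: 10. Longest linear sequence: 7 steps (steps 4, 5, 6, 7, 8, 9, 10, from 4-hydroxybenzaldehyde).

Steps most likely to fail:

1. Step 8 (carries the label). What may go wrong: loss of 3-(benzyloxy)phenol from 14 by β-elimination before cyclisation, consumption of cation 16 by self-condensation with ring A of a second molecule, or poor facial selectivity at C4. Fallback with known chemistry, setting out from 14 and coming back at 17: Pinnick oxidation of 14 (NaClO2, NaH2PO4, 2-methylbut-2-ene, tBuOH/H2O) should give (3S)-3-[3-(benzyloxy)phenoxy]-3-[4-(pivaloyloxy)phenyl]propanoic acid F1. Intramolecular Friedel–Crafts acylation (trifluoroacetic anhydride, CH2Cl2, 0 °C) should then close the ring to (2S)-7-(benzyloxy)-4'-(pivaloyloxy)flavanone F2. NaBH4 (THF/MeOH, −20 °C) should reduce it to the 2,4-cis alcohol (2S,4S)-7-(benzyloxy)-4'-(pivaloyloxy)flavan-4-ol F3; both operations are kept cold and short so that C2 is not scrambled by opening of the flavanone to the chalcone. The separate TMSOTf-catalysed Friedel–Crafts coupling of F3 with 5 at −78 °C then gives 17, with ring closure and interflavan bond formation decoupled.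

2. Step 3. What may go wrong: oligomerisation, because dimer 5 competes with 2 for the C4 cation, and incomplete 4→8 versus 4→6 regioselectivity. Fallback, setting out from 4 and coming back at 5: exchange of the 4-alkoxy group for a thio leaving group with 2-mercaptobenzothiazole and BF3·OEt2 (CH2Cl2, 0 °C) should give 4β-(1,3-benzothiazol-2-ylsulfanyl)-5,7,4'-tri-O-benzyl-(−)-epiafzelechin F4. Thiophilic activation of F4 with AgBF4 (THF, 0 °C) in the presence of 2 then forms 5 under conditions that do not re-ionise the product.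

3. Step 7. What may go wrong: oxidation of the electron-rich resorcinol diether ring by ozone, and β-elimination of the phenol from 14 during work-up. Fallback, setting out from 12 and coming back at 14: dihydroxylation with OsO4 (2 mol %) and N-methylmorpholine N-oxide in acetone/H2O should give 4-[(1S)-1-[3-(benzyloxy)phenoxy]-3,4-dihydroxybutyl]phenyl pivalate F5. Glycol cleavage of F5 with NaIO4 on silica gel (CH2Cl2, 0 °C) then releases 14, which is filtered and taken directly into step 8.

Further compounds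
F1 | step 8 | (3S)-3-[3-(benzyloxy)phenoxy]-3-[4-(pivaloyloxy)phenyl]propanoic acid | CC(C)(C)C(=O)Oc1ccc(cc1)[C@@H](Oc1cccc(OCc2ccccc2)c1)CC(O)=O
F2 | step 8 | (2S)-7-(benzyloxy)-4'-(pivaloyloxy)flavanone | CC(C)(C)C(=O)Oc1ccc(cc1)[C@@H]1CC(=O)c2ccc(OCc3ccccc3)cc2O1
F3 | step 8 | (2S,4S)-7-(benzyloxy)-4'-(pivaloyloxy)flavan-4-ol (2,4-cis) | CC(C)(C)C(=O)Oc1ccc(cc1)[C@@H]1C[C@H](O)c2ccc(OCc3ccccc3)cc2O1
F4 | step 3 | 4β-(1,3-benzothiazol-2-ylsulfanyl)-5,7,4'-tri-O-benzyl-(−)-epiafzelechin | O(Cc1ccccc1)c1cc(OCc2ccccc2)c2c(c1)O[C@H](c1ccc(OCc3ccccc3)cc1)[C@H](O)[C@H]2Sc1nc2ccccc2s1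
F5 | step 7 | 4-[(1S)-1-[3-(benzyloxy)phenoxy]-3,4-dihydroxybutyl]phenyl pivalate (epimers at the secondary carbinol) | CC(C)(C)C(=O)Oc1ccc(cc1)[C@@H](Oc1cccc(OCc2ccccc2)c1)CC(O)CO
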